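**Plan**
- Retrosynthetic cuts, in order: the C11–OOH bond (with the C6=C7 shift), the angelate C–O bond, the C7=C11 alkene (back to a β-silyloxy ketone), C4–C15, C5–C6 (ring B), C7–C8, C3–O, and the C10–C9 bond.
- Enabling feature: C5 is α to the C4 carbonyl of ring A and C6 is β to the C8 carbonyl of ring B, so C5–C6 is the bond a ring-A ketone enolate makes with an α-methylene ketone whose α-carbon C7 already carries C11.
- Forward: ring A comes from 3-methylcyclohexenone (C9/C8 enter as a vinyl group, C3 is oxygenated); the C11 fragment from 2-methylbut-3-yn-2-ol is joined at C7–C8; ring B closes by the Michael step; C15, the isopropylidene, the angelate and the hydroperoxide follow.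
- Stereochemistry: C10 by catalyst-controlled conjugate addition; C5 and C3 by base equilibration relative to C10 in the ring closure; C4 by chelation-controlled equatorial Grignard attack opposite the axial C10 methyl; the ene reaction creates no stereocentre.

Key step: step 11

Remark: eudesmane numbering is used for every carbon (ring A = C1–C5 and C10; ring B = C5–C10; C11 carries C12/C13; C14 on C10; C15 on C4).
Remark: the Rubottom step is not expected to be face-selective, so 7–11, 17 and 18 are carried as mixtures of the two epimers at the oxygen-bearing carbon C3; names and SMILES of 9–11, 17 and 18 show the 3S epimer, and this centre is equilibrated in step 11.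

Step 1
Reactants: 1 3-methylcyclohex-2-en-1-one; 2 ethynyltrimethylsilane
Product: 4 (3S)-3-methyl-3-[1-(trimethylsilyl)ethenyl]cyclohexan-1-one, via alkenylalane 3 (not isolated)
Conditions: 2, iBu2AlH, hexane/THF, 55 °C; then 1, Cu(OTf)2 (5 mol %), chiral sulfonate-bearing N-heterocyclic carbene ligand (5 mol %, the enantiomer that gives the 3S adduct), THF, −15 °C → rt; aq. potassium sodium tartrate
Reagents that add atoms: none
Why: Copper-catalysed asymmetric conjugate addition of an alkenylaluminium reagent (from syn-hydroalumination of the silylalkyne, aluminium geminal to silicon) to a β-substituted cyclic enone is a known route to quaternary centres, and the chiral carbene on copper decides which enone face is attacked, so C10 is set here under catalyst control.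

Step 2
Reactants: 4 (3S)-3-methyl-3-[1-(trimethylsilyl)ethenyl]cyclohexan-1-one
Product: 5 (3S)-3-ethenyl-3-methylcyclohexan-1-one
Conditions: CF3CO2H, CH2Cl2, 0 °C → rt
Reagents that add atoms: none
Why: Protodesilylation of a vinylsilane: the proton adds at the silicon-bearing carbon, the β-silyl cation loses the silyl group to trifluoroacetate, and the quaternary centre is untouched.

Step 3
Reactants: 5 (3S)-3-ethenyl-3-methylcyclohexan-1-one
Product: 6 (5S)-5-ethenyl-5-methyl-1-(trimethylsilyloxy)cyclohex-1-ene
Conditions: LiN(iPr)2, THF, −78 °C; Me3SiCl, Et3N; pentane extraction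
Reagents that add atoms: chlorotrimethylsilane, C[Si](C)(C)Cl
Why: Kinetic deprotonation takes the less hindered α-methylene remote from the quaternary carbon, and O-silylation traps that regioisomer as the silyl enol ether.

Step 4
Reactants: 6 (5S)-5-ethenyl-5-methyl-1-(trimethylsilyloxy)cyclohex-1-ene
Product: 9 (2S,5S)-5-ethenyl-2-hydroxy-5-methylcyclohexan-1-one (plus its 2R epimer), via silyloxy epoxide 7 (not isolated), via silyloxy ketone 8 (not isolated)
Conditions: mCPBA, NaHCO3, CH2Cl2, −20 → 0 °C; then 1 M HCl, THF, 0 °C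
Reagents that add atoms: 3-chloroperoxybenzoic acid, OOC(=O)c1cccc(Cl)c1
Why: Rubottom oxidation: the electron-rich enol ether is epoxidised much faster than the vinyl group, the silyloxy epoxide opens with 1,4-silyl shift to the α-silyloxy ketone and acid frees the α-ketol; the new centre C3 forms without useful face selectivity and is corrected in step 11.

Step 5
Reactants: 9 (2S,5S)-5-ethenyl-2-hydroxy-5-methylcyclohexan-1-one (plus its 2R epimer)
Product: 10 (2S,5S)-2-(benzyloxy)-5-ethenyl-5-methylcyclohexan-1-one (plus its 2R epimer)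
Conditions: benzyl 2,2,2-trichloroacetimidate, TfOH (5 mol %), CH2Cl2/cyclohexane, 0 °C → rt
Reagents that add atoms: benzyl 2,2,2-trichloroacetimidate, N=C(OCc1ccccc1)C(Cl)(Cl)Cl
Why: Acid-catalysed O-benzylation with a trichloroacetimidate avoids the basic conditions under which an α-ketol would enolise or rearrange, and gives an ether that is inert to alkoxide and cannot migrate.

Step 6
Reactants: 10 (2S,5S)-2-(benzyloxy)-5-ethenyl-5-methylcyclohexan-1-one (plus its 2R epimer)
Product: 11 2-[(1R,4S)-4-(benzyloxy)-1-methyl-3-oxocyclohexyl]acetaldehyde (plus its 4R epimer)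
Conditions: PdCl2(PhCN)2 (10 mol %), CuCl2·2H2O (10 mol %), AgNO2 (5 mol %), O2 (1 atm), t-BuOH/MeNO2 15:1, rt
Reagents that add atoms: dioxygen, O=O
Why: Nitrite-modified Wacker oxidation delivers oxygen to the terminal carbon (anti-Markovnikov), a preference that the adjacent quaternary carbon reinforces, so the vinyl group becomes the C8 aldehyde without touching the ketone or the benzyl ether.

Step 7
Reactants: 12 2-methylbut-3-yn-2-ol
Product: 13 triethyl[(2-methylbut-3-yn-2-yl)oxy]silane
Conditions: Et3SiOTf, 2,6-lutidine, CH2Cl2, −78 → 0 °C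
Reagents that add atoms: triethylsilyl trifluoromethanesulfonate, CC[Si](CC)(CC)OS(=O)(=O)C(F)(F)F
Why: A silyl triflate with a hindered pyridine base is the standard silylation of a tertiary alcohol.

Step 8
Reactants: 13 triethyl[(2-methylbut-3-yn-2-yl)oxy]silane
Product: 15 triethyl[(3-iodo-2-methylbut-3-en-2-yl)oxy]silane, via alkenylstannane 14 (not isolated)
Conditions: Bu3SnH, Mo(CO)3(CNtBu)3 (2 mol %), hydroquinone, THF, 55 °C; then I2, CH2Cl2, 0 °C
Reagents that add atoms: iodine, II
Why: Molybdenum-catalysed hydrostannation of a terminal propargylic ether places tin on the internal carbon, and iododestannylation then replaces tin by iodine at the same sp2 carbon.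

Step 9
Reactants: 11 2-[(1R,4S)-4-(benzyloxy)-1-methyl-3-oxocyclohexyl]acetaldehyde (plus its 4R epimer); 15 triethyl[(3-iodo-2-methylbut-3-en-2-yl)oxy]silane
Product: 17 (2S,5R)-2-(benzyloxy)-5-{2-hydroxy-4-methyl-3-methylidene-4-[(triethylsilyl)oxy]pentyl}-5-methylcyclohexan-1-one (both carbinol epimers), via alkenylchromium 16 (not isolated)
Conditions: CrCl2 (4 equiv), NiCl2 (1 mol %), DMF, rt
Reagents that add atoms: none
Why: Nozaki–Hiyama–Kishi coupling: nickel activates the C–I bond, chromium takes over the alkenyl group, and the resulting alkenylchromium adds to the aldehyde but not to the ketone; the carbinol centre forms unselectively and is removed in step 10.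

Step 10
Reactants: 17 (2S,5R)-2-(benzyloxy)-5-{2-hydroxy-4-methyl-3-methylidene-4-[(triethylsilyl)oxy]pentyl}-5-methylcyclohexan-1-one
Product: 18 (2S,5R)-2-(benzyloxy)-5-methyl-5-{4-methyl-3-methylidene-2-oxo-4-[(triethylsilyl)oxy]pentyl}cyclohexan-1-one (plus its 2R epimer)
Conditions: Dess–Martin periodinane, NaHCO3, CH2Cl2, 0 °C → rt
Reagents that add atoms: none
Why: Dess–Martin oxidation under buffered neutral conditions turns the secondary allylic alcohol into the α-methylene ketone without enolising the α-benzyloxy ketone or losing the tertiary silyl ether.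

Step 11
Reactants: 18 (2S,5R)-2-(benzyloxy)-5-methyl-5-{4-methyl-3-methylidene-2-oxo-4-[(triethylsilyl)oxy]pentyl}cyclohexan-1-one (plus its 2R epimer)
Product: 20 3β-(benzyloxy)-11-[(triethylsilyl)oxy]-15-nor-5α-eudesmane-4,8-dione (trans-fused; 3S,5R,7R,10R), via cis-fused adduct 19 (not isolated)
Conditions: NaOMe (0.3 equiv), MeOH/THF 4:1, 0 → 23 °C; AcOH quench; recovered cis-fused or 3-epi material is returned to the same conditions
Reagents that add atoms: none
Why: Methoxide reversibly enolises both ketones, but only the C4/C5 enolate has a six-membered transition state to the unsubstituted terminus C6 of the α-methylene ketone, so conjugate addition forms C5–C6 and a C7/C8 enolate that methanol protonates at once (intramolecular Michael addition of a ketone enolate to a tethered enone, the ring-closing half of a base-mediated Michael annulation). Ring B closes in the 6-endo-trig mode, both C6 and C7 lying in the new ring. Because C6 must reach the enolate carbon from the side of the C10–C9 tether, the first-formed adduct 19 is cis-fused; C5, now α to the C4 ketone, is then epimerised by the same base, and the trans-fused decalone with the C10 methyl as its only axial group should predominate at equilibrium, although the angular methyl makes that margin modest. C7 ends with its bulky side chain equatorial (7β) through axial protonation from the open α face and equilibration, and C3 equilibrates to the equatorial 3β-benzyloxy epimer, which is why the Rubottom mixture converges here. The step needs regioselectivity among the enolates, secured by ring size (attack from C3 would give an eight-membered ring and the C9 enolate cannot reach C6), and survival of the β-silyloxy ketone, secured by the protic medium that keeps the C7 enolate too short-lived to expel silanolate.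

Step 12
Reactants: 20 3β-(benzyloxy)-11-[(triethylsilyl)oxy]-15-nor-5α-eudesmane-4,8-dione
Product: 21 3β-hydroxy-11-[(triethylsilyl)oxy]-15-nor-5α-eudesmane-4,8-dione (3S,5R,7R,10R)
Conditions: H2 (1 atm), Pd/C (10 %), EtOAc, rt
Reagents that add atoms: none
Why: Hydrogenolysis of the benzyl ether over palladium is neutral and, since 20 holds no alkene, touches nothing else, so C3 and C5 keep their configurations.

Step 13
Reactants: 21 3β-hydroxy-11-[(triethylsilyl)oxy]-15-nor-5α-eudesmane-4,8-dione
Product: 22 3β,4β-dihydroxy-11-[(triethylsilyl)oxy]-5α-eudesman-8-one (4α-methyl; 3S,4R,5R,7R,10R)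
Conditions: MeMgBr (3.5 equiv), THF, −78 → −40 °C; aq. NH4Cl
Reagents that add atoms: methylmagnesium bromide, C[Mg]Br
Why: Chelation-controlled Grignard addition: the first equivalent makes the C3 magnesium alkoxide, which chelates and activates the C4 carbonyl over the hindered C8 ketone, and methyl then enters equatorially from the α face because the β face is shielded by the axial C10 methyl, giving 4α-CH3 and 4β-OH (4R).

Step 14
Reactants: 22 3β,4β-dihydroxy-11-[(triethylsilyl)oxy]-5α-eudesman-8-one
Product: 23 3β,4β-dihydroxy-5α-eudesm-7(11)-en-8-one (3S,4R,5R,10R)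
Conditions: DBU (5 equiv), toluene, 90 °C
Reagents that add atoms: none
Why: E1cB elimination: the amidine enolises the C8 ketone toward C7 and triethylsilanolate leaves from C11, which can only give the conjugated 7(11)-alkene, while C5 is no longer next to a carbonyl and cannot epimerise.

Step 15
Reactants: 23 3β,4β-dihydroxy-5α-eudesm-7(11)-en-8-one; 24 angelic acid
Product: 26 3β-[(Z)-2-methylbut-2-enoyloxy]-4β-hydroxy-5α-eudesm-7(11)-en-8-one (3S,4R,5R,10R), via mixed anhydride 25 (not isolated)
Conditions: 24, 2,4,6-trichlorobenzoyl chloride, Et3N, toluene, rt; then 23, 80 °C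
Reagents that add atoms: none
Why: Yamaguchi-type mixed-anhydride esterification run without a nucleophilic amine catalyst keeps the Z geometry of the angeloyl group, and only the secondary equatorial C3 hydroxyl is acylated because the tertiary axial C4 hydroxyl is too hindered.

Step 16
Reactants: 26 3β-[(Z)-2-methylbut-2-enoyloxy]-4β-hydroxy-5α-eudesm-7(11)-en-8-one
Product: 27 3β-angeloyloxy-4β-hydroxy-11-hydroperoxy-5α-eudesm-6-en-8-one (3S,4R,5R,10R)
Conditions: O2, tetraphenylporphyrin (cat.), visible light, CH2Cl2, 0 °C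
Reagents that add atoms: dioxygen, O=O
Why: Schenck ene reaction of singlet oxygen with an s-cis enone: oxygen bonds to the β-carbon C11, hydrogen is taken from C6 (the alkyl group geminal to the acyl group on C7) and the double bond moves to C6=C7 in conjugation with C8=O, creating no stereocentre, while the electron-poor angelate should react much more slowly.

**Compound list**
1 | 3-methylcyclohex-2-en-1-one | CC1=CC(=O)CCC1 | starting material
2 | ethynyltrimethylsilane | C#C[Si](C)(C)C | starting material
3 | diisobutyl[1-(trimethylsilyl)ethenyl]alane | C=C([Si](C)(C)C)[Al](CC(C)C)CC(C)C | intermediate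
4 | (3S)-3-methyl-3-[1-(trimethylsilyl)ethenyl]cyclohexan-1-one | C=C([Si](C)(C)C)[C@@]1(C)CCCC(=O)C1 | intermediate
5 | (3S)-3-ethenyl-3-methylcyclohexan-1-one | C=C[C@@]1(C)CCCC(=O)C1 | intermediate
6 | (5S)-5-ethenyl-5-methyl-1-(trimethylsilyloxy)cyclohex-1-ene | C=C[C@@]1(C)CCC=C(O[Si](C)(C)C)C1 | intermediate
7 | (3S)-3-ethenyl-3-methyl-1-(trimethylsilyloxy)-7-oxabicyclo[4.1.0]heptane (both epoxide faces) | C=C[C@@]1(C)CCC2OC2(O[Si](C)(C)C)C1 | intermediate
8 | (5S)-5-ethenyl-5-methyl-2-(trimethylsilyloxy)cyclohexan-1-one (both C2 epimers) | C=C[C@@]1(C)CCC(O[Si](C)(C)C)C(=O)C1 | intermediate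
9 | (2S,5S)-5-ethenyl-2-hydroxy-5-methylcyclohexan-1-one (2R epimer also present) | C=C[C@@]1(C)CC[C@H](O)C(=O)C1 | intermediate
10 | (2S,5S)-2-(benzyloxy)-5-ethenyl-5-methylcyclohexan-1-one (2R epimer also present) | C=C[C@@]1(C)CC[C@H](OCc2ccccc2)C(=O)C1 | intermediate
11 | 2-[(1R,4S)-4-(benzyloxy)-1-methyl-3-oxocyclohexyl]acetaldehyde (4R epimer also present) | O=CC[C@@]1(C)CC[C@H](OCc2ccccc2)C(=O)C1 | intermediate
12 | 2-methylbut-3-yn-2-ol | CC(C)(O)C#C | starting material
13 | triethyl[(2-methylbut-3-yn-2-yl)oxy]silane | CC[Si](CC)(CC)OC(C)(C)C#C | intermediate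
14 | tributyl{3-methyl-3-[(triethylsilyl)oxy]but-1-en-2-yl}stannane | C=C([Sn](CCCC)(CCCC)CCCC)C(C)(C)O[Si](CC)(CC)CC | intermediate
15 | triethyl[(3-iodo-2-methylbut-3-en-2-yl)oxy]silane | C=C(I)C(C)(C)O[Si](CC)(CC)CC | intermediate
16 | dichloro{3-methyl-3-[(triethylsilyl)oxy]but-1-en-2-yl}chromium | C=C([Cr](Cl)Cl)C(C)(C)O[Si](CC)(CC)CC | intermediate
17 | (2S,5R)-2-(benzyloxy)-5-{2-hydroxy-4-methyl-3-methylidene-4-[(triethylsilyl)oxy]pentyl}-5-methylcyclohexan-1-one (both carbinol epimers; 2R epimer also present) | C=C(C(C)(C)O[Si](CC)(CC)CC)C(O)C[C@@]1(C)CC[C@H](OCc2ccccc2)C(=O)C1 | intermediate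
18 | (2S,5R)-2-(benzyloxy)-5-methyl-5-{4-methyl-3-methylidene-2-oxo-4-[(triethylsilyl)oxy]pentyl}cyclohexan-1-one (2R epimer also present) | C=C(C(C)(C)O[Si](CC)(CC)CC)C(=O)C[C@@]1(C)CC[C@H](OCc2ccccc2)C(=O)C1 | intermediate
19 | 3β-(benzyloxy)-11-[(triethylsilyl)oxy]-15-nor-5β-eudesmane-4,8-dione (cis-fused 5-epimer of 20, drawn with the C3 and C7 configurations of 20) | c1ccccc1CO[C@H]1CC[C@]2(C)CC(=O)[C@@H](C(C)(C)O[Si](CC)(CC)CC)C[C@@H]2C1=O | intermediate
20 | 3β-(benzyloxy)-11-[(triethylsilyl)oxy]-15-nor-5α-eudesmane-4,8-dione (trans-fused, 10β-methyl, 7β side chain; 3S,5R,7R,10R) | c1ccccc1CO[C@H]1CC[C@]2(C)CC(=O)[C@@H](C(C)(C)O[Si](CC)(CC)CC)C[C@H]2C1=O | intermediate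
21 | 3β-hydroxy-11-[(triethylsilyl)oxy]-15-nor-5α-eudesmane-4,8-dione (3S,5R,7R,10R) | O[C@H]1CC[C@]2(C)CC(=O)[C@@H](C(C)(C)O[Si](CC)(CC)CC)C[C@H]2C1=O | intermediate
22 | 3β,4β-dihydroxy-11-[(triethylsilyl)oxy]-5α-eudesman-8-one (4α-methyl; 3S,4R,5R,7R,10R) | O[C@H]1CC[C@]2(C)CC(=O)[C@@H](C(C)(C)O[Si](CC)(CC)CC)C[C@H]2[C@@]1(C)O | intermediate
23 | 3β,4β-dihydroxy-5α-eudesm-7(11)-en-8-one (3S,4R,5R,10R) | O[C@H]1CC[C@]2(C)CC(=O)C(=C(C)C)C[C@H]2[C@@]1(C)O | intermediate
24 | angelic acid, (Z)-2-methylbut-2-enoic acid | C/C=C(/C)C(=O)O | starting material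
25 | (Z)-2-methylbut-2-enoic 2,4,6-trichlorobenzoic anhydride | C/C=C(/C)C(=O)OC(=O)c1c(Cl)cc(Cl)cc1Cl | intermediate
26 | 3β-[(Z)-2-methylbut-2-enoyloxy]-4β-hydroxy-5α-eudesm-7(11)-en-8-one (3S,4R,5R,10R) | C/C=C(/C)C(=O)O[C@H]1CC[C@]2(C)CC(=O)C(=C(C)C)C[C@H]2[C@@]1(C)O | intermediate
27 | 3β-angeloyloxy-4β-hydroxy-11-hydroperoxy-5α-eudesm-6-en-8-one (3S,4R,5R,10R) | C/C=C(/C)C(=O)O[C@H]1CC[C@]2(C)CC(=O)C(C(C)(C)OO)=C[C@H]2[C@@]1(C)O | target

**Step count and risks**
Total steps: 16. Longest linear sequence: 14 (steps 1–6 and 9–16); steps 7–8 make the C11 fragment.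

Steps most likely to fail:

1. Step 11. The equilibration may stop short of the trans ring fusion, because an angular methyl narrows the cis/trans gap of decal-4-ones, and long exposure to base may let the C7 enolate expel silanolate. Fallback, setting out from 20 (as its mixture of C5 epimers) and returning at 21: C5 is set by hydrogenation instead of equilibration. LiN(iPr)2 (2.5 equiv) and Me3SiCl at −78 °C should deprotonate the α-benzyloxy ketone on its far side (C5) and the ring-B ketone at C9, giving 3β-(benzyloxy)-4,8-bis(trimethylsilyloxy)-11-[(triethylsilyl)oxy]-15-noreudesma-4,8-diene F1. Saegusa–Ito oxidation (Pd(OAc)2, MeCN, rt) can dehydrogenate only the ring-A enol ether, toward C6, because the ring-B enol ether has no β-hydrogen on C10 and reverts to the ketone on work-up; this gives 3β-(benzyloxy)-11-[(triethylsilyl)oxy]-15-noreudesm-5-ene-4,8-dione F2. Hydrogenation over Pd/C (H2, EtOAc) should add hydrogen to C5=C6 from the α face, opposite the angular methyl, and cleave the benzyl ether in the same operation, giving 21 directly and replacing step 12.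

2. Step 16. The electron-poor, tetrasubstituted enone may take up singlet oxygen slowly, so that ene oxidation of the angelate double bond or hydrogen abstraction from the C12/C13 methyl groups competes during long irradiation. Fallback, setting out from 23 and returning at 27: the photo-oxygenation is run before the ester is present. Diol 23 under the conditions of step 16 should give 3β,4β-dihydroxy-11-hydroperoxy-5α-eudesm-6-en-8-one F3. Et3SiCl and imidazole (CH2Cl2, 0 °C) mask the more acidic hydroperoxide as 3β,4β-dihydroxy-11-(triethylsilylperoxy)-5α-eudesm-6-en-8-one F4. Acylation as in step 15 gives 3β-angeloyloxy-4β-hydroxy-11-(triethylsilylperoxy)-5α-eudesm-6-en-8-one F5, and HF·pyridine (THF, 0 °C) frees the hydroperoxide to give 27.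

3. Step 15. Heating the hindered C3 alcohol with the mixed anhydride may be sluggish and may isomerise the Z acyl group to the tiglate. Fallback, setting out from 23 and returning at 26: the Z alkene is built on the ester. Diol 23 is acylated with 2-[bis(2,2,2-trifluoroethoxy)phosphoryl]propanoic acid (EDC, DMAP, CH2Cl2) to give 3β-{2-[bis(2,2,2-trifluoroethoxy)phosphoryl]propanoyloxy}-4β-hydroxy-5α-eudesm-7(11)-en-8-one F6. Still–Gennari olefination with acetaldehyde (KN(SiMe3)2, 18-crown-6, THF, −78 °C) should then form the (Z)-2-methylbut-2-enoate, that is 26.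

Further compounds
F1 | step 11 | 3β-(benzyloxy)-4,8-bis(trimethylsilyloxy)-11-[(triethylsilyl)oxy]-15-noreudesma-4,8-diene | c1ccccc1CO[C@H]1CC[C@]2(C)C=C(O[Si](C)(C)C)[C@@H](C(C)(C)O[Si](CC)(CC)CC)CC2=C1O[Si](C)(C)C
F2 | step 11 | 3β-(benzyloxy)-11-[(triethylsilyl)oxy]-15-noreudesm-5-ene-4,8-dione | c1ccccc1CO[C@H]1CC[C@]2(C)CC(=O)[C@@H](C(C)(C)O[Si](CC)(CC)CC)C=C2C1=O
F3 | step 16 | 3β,4β-dihydroxy-11-hydroperoxy-5α-eudesm-6-en-8-one | O[C@H]1CC[C@]2(C)CC(=O)C(C(C)(C)OO)=C[C@H]2[C@@]1(C)O
F4 | step 16 | 3β,4β-dihydroxy-11-(triethylsilylperoxy)-5α-eudesm-6-en-8-one | O[C@H]1CC[C@]2(C)CC(=O)C(C(C)(C)OO[Si](CC)(CC)CC)=C[C@H]2[C@@]1(C)O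
F5 | step 16 | 3β-angeloyloxy-4β-hydroxy-11-(triethylsilylperoxy)-5α-eudesm-6-en-8-one | C/C=C(/C)C(=O)O[C@H]1CC[C@]2(C)CC(=O)C(C(C)(C)OO[Si](CC)(CC)CC)=C[C@H]2[C@@]1(C)O
F6 | step 15 | 3β-{2-[bis(2,2,2-trifluoroethoxy)phosphoryl]propanoyloxy}-4β-hydroxy-5α-eudesm-7(11)-en-8-one (both epimers at the phosphonate carbon) | CC(C(=O)O[C@H]1CC[C@]2(C)CC(=O)C(=C(C)C)C[C@H]2[C@@]1(C)O)P(=O)(OCC(F)(F)F)OCC(F)(F)F
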